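**Plan**

- Retrosynthesis: the ring C C–I bond is traced back to a nitro group. The bond between the ring A oxygen and the ring B carbon is cut to a ring A phenoxide and a ring B aryl(2,4,6-trimethoxyphenyl)iodonium salt. The bond between the ring B oxygen and the ring C carbon is cut by SNAr. The ring A C–O(sulfate) bond is cut to 2,4-dibromophenol and peroxydisulfate.
- Enabling feature: ring A is a catechol. Its oxygen on C1, meta to the bromines at C3 and C5, is the sulfate ester; its oxygen on C2, flanked by bromine, is the ether. C1 is therefore the one free ortho carbon of 2,4-dibromophenol and can receive its oxygen already sulfated.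
- Forward order: no ring is formed. Ring A sulfate is made, ring B is joined to ring C by SNAr, the only iodine of that ether is raised to an iodonium salt, and ring A is joined to ring B without metal. The ring C iodine is developed from the nitro group last, because a ring C iodide present earlier would be oxidised together with the ring B iodide.
- Stereochemistry: the target has no stereocentre.

Key step: step 1

Assumption: the sulfate monoesters 4, 12, 13 and 15 are drawn as hydrogen sulfates, like the target, but would be made and handled as potassium salts near pH 7; 5-bromo-2-iodophenol is taken as a purchasable compound.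

**Route**

Step 1
Reactants: 1 2,4-dibromophenol; 2 potassium peroxydisulfate (K2S2O8)
Product: 4 3,5-dibromo-2-hydroxyphenyl hydrogen sulfate, via dienone sulfate 3 (not isolated)
Conditions: 2 (0.8 equiv) added in portions to 1 in aq. KOH (2 M), 0 → 20 °C, 48 h; H2SO4 to pH 7; unreacted 1 extracted
Reagents that add atoms: none
Why: In aqueous KOH the phenolate of 1 reacts as a carbon nucleophile, and its C6, the only unsubstituted ortho carbon, attacks one peroxide oxygen of the peroxydisulfate dianion with loss of sulfate, so the new C–O bond forms with the sulfate group already on the oxygen. The resulting dienone sulfate 3 enolises at once to the catechol monosulfate 4, in which the original phenol oxygen is still free. The closest known reaction type is the Elbs persulfate oxidation of phenols in its ortho mode, which takes over when the para position is blocked. No ring is closed and no stereocentre remains, since the sp3 carbon of 3 is lost on enolisation. The step needs site selectivity, which the bromines at C2 and C4 secure by occupying the para and the other ortho carbon, and it needs restraint against further oxidation of 4, which is addressed by keeping 2 as the limiting reagent at low temperature.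

Step 2
Reactants: 5 5-bromo-2-iodophenol
Product: 7 2,3,4-tribromo-6-iodophenol, via 4,5-dibromo-2-iodophenol 6 (not isolated)
Conditions: NBS (2.05 equiv), MeCN, 0 °C → rt
Reagents that add atoms: N-bromosuccinimide, O=C1CCC(=O)N1Br
Why: Electrophilic aromatic bromination directed by the hydroxyl should fill the free para and then the free ortho carbon, giving three contiguous bromines, while the meta C–H stays and two equivalents at low temperature should leave the iodine in place.

Step 3
Reactants: 7 2,3,4-tribromo-6-iodophenol; 8 4-bromo-1-fluoro-2-nitrobenzene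
Product: 9 1,2,3-tribromo-4-(4-bromo-2-nitrophenoxy)-5-iodobenzene
Conditions: K2CO3, DMF, 80 °C
Reagents that add atoms: none
Why: This is an SNAr reaction in which the hindered phenoxide of 7 displaces the fluoride activated by the ortho nitro group, and the bromines and the iodine are not activated for substitution.

Step 4
Reactants: 9 1,2,3-tribromo-4-(4-bromo-2-nitrophenoxy)-5-iodobenzene
Product: 11 [3,4,5-tribromo-2-(4-bromo-2-nitrophenoxy)phenyl](2,4,6-trimethoxyphenyl)iodonium tosylate, via hydroxy(tosyloxy)iodoarene 10 (not isolated)
Conditions: mCPBA, TsOH·H2O, MeCN, 77 °C; then 1,3,5-trimethoxybenzene, 77 °C → rt; Et2O trituration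
Reagents that add atoms: p-toluenesulfonic acid monohydrate, Cc1ccc(cc1)S(=O)(=O)O.O; 1,3,5-trimethoxybenzene, COc1cc(OC)cc(OC)c1; mCPBA, OOC(=O)c1cccc(Cl)c1 (its oxygen is kept only in 10)
Why: This is the one-pot oxidation of an aryl iodide to trivalent iodine followed by electrophilic aromatic substitution on trimethoxybenzene, and it should be clean because 9 holds a single iodine and its nitro-deactivated ring C cannot act as an internal arene nucleophile.

Step 5
Reactants: 4 3,5-dibromo-2-hydroxyphenyl hydrogen sulfate; 11 [3,4,5-tribromo-2-(4-bromo-2-nitrophenoxy)phenyl](2,4,6-trimethoxyphenyl)iodonium tosylate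
Product: 12 3,5-dibromo-2-[3,4,5-tribromo-2-(4-bromo-2-nitrophenoxy)phenoxy]phenyl hydrogen sulfate
Conditions: K2CO3, DMF, rt → 45 °C, dark
Reagents that add atoms: none
Why: This is a metal-free O-arylation of a phenoxide with a diaryliodonium salt, in which ligand exchange at trivalent iodine and ligand coupling should transfer the electron-poor, ortho-substituted ring B and not the trimethoxyphenyl group, with the six C–Br bonds untouched and the sulfate anion not nucleophilic enough to compete.

Step 6
Reactants: 12 3,5-dibromo-2-[3,4,5-tribromo-2-(4-bromo-2-nitrophenoxy)phenoxy]phenyl hydrogen sulfate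
Product: 13 2-[2-(2-amino-4-bromophenoxy)-3,4,5-tribromophenoxy]-3,5-dibromophenyl hydrogen sulfate
Conditions: Fe powder, NH4Cl, EtOH/H2O, 70 °C
Reagents that add atoms: none
Why: This is a Béchamp-type iron reduction of the nitro group in a nearly neutral medium, under which aryl bromides and the sulfate monoester anion are expected to persist.

Step 7
Reactants: 13 2-[2-(2-amino-4-bromophenoxy)-3,4,5-tribromophenoxy]-3,5-dibromophenyl hydrogen sulfate
Product: 15 bromoiesol B sulfate, 3,5-dibromo-2-[3,4,5-tribromo-2-(4-bromo-2-iodophenoxy)phenoxy]phenyl hydrogen sulfate, via diazonium inner salt 14 (not isolated)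
Conditions: NaNO2, aq. H2SO4 (0.5 M) with a little MeCN, 0 °C, 20 min; KI, 0 °C → rt; KHCO3 to pH 7; reversed-phase chromatography
Reagents that add atoms: potassium iodide, [K+].[I-]; sodium nitrite, [Na+].[O-]N=O (its nitrogen is kept only in 14)
Why: This is a Sandmeyer-type diazotisation and iodide substitution that needs no copper, the cold dilute aqueous acid and short contact time should spare the aryl sulfate, and Pschorr closure to a dibenzofuran is excluded because both ortho carbons of ring B next to the ether oxygen are substituted.

**Compound list**

1 | 2,4-dibromophenol | Oc1ccc(Br)cc1Br | starting material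
2 | potassium peroxydisulfate (K2S2O8) | [K+].[K+].[O-]S(=O)(=O)OOS(=O)(=O)[O-] | starting material
3 | 3,5-dibromo-2-oxocyclohexa-3,5-dien-1-yl hydrogen sulfate (dienone sulfate, racemic, transient) | O=C1C(Br)=CC(Br)=CC1OS(=O)(=O)O | intermediate (not isolated)
4 | 3,5-dibromo-2-hydroxyphenyl hydrogen sulfate | O=S(=O)(O)Oc1cc(Br)cc(Br)c1O | intermediate
5 | 5-bromo-2-iodophenol | Oc1cc(Br)ccc1I | starting material
6 | 4,5-dibromo-2-iodophenol | Oc1cc(Br)c(Br)cc1I | intermediate (not isolated)
7 | 2,3,4-tribromo-6-iodophenol | Oc1c(I)cc(Br)c(Br)c1Br | intermediate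
8 | 4-bromo-1-fluoro-2-nitrobenzene | [O-][N+](=O)c1cc(Br)ccc1F | starting material
9 | 1,2,3-tribromo-4-(4-bromo-2-nitrophenoxy)-5-iodobenzene | [O-][N+](=O)c1cc(Br)ccc1Oc1c(I)cc(Br)c(Br)c1Br | intermediate
10 | 1-[hydroxy(tosyloxy)iodo]-3,4,5-tribromo-2-(4-bromo-2-nitrophenoxy)benzene | Cc1ccc(cc1)S(=O)(=O)OI(O)c1cc(Br)c(Br)c(Br)c1Oc1ccc(Br)cc1[N+](=O)[O-] | intermediate (not isolated)
11 | [3,4,5-tribromo-2-(4-bromo-2-nitrophenoxy)phenyl](2,4,6-trimethoxyphenyl)iodonium tosylate | COc1cc(OC)c([I+]c2cc(Br)c(Br)c(Br)c2Oc2ccc(Br)cc2[N+](=O)[O-])c(OC)c1.Cc1ccc(cc1)S(=O)(=O)[O-] | intermediate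
12 | 3,5-dibromo-2-[3,4,5-tribromo-2-(4-bromo-2-nitrophenoxy)phenoxy]phenyl hydrogen sulfate | O=S(=O)(O)Oc1cc(Br)cc(Br)c1Oc1cc(Br)c(Br)c(Br)c1Oc1ccc(Br)cc1[N+](=O)[O-] | intermediate
13 | 2-[2-(2-amino-4-bromophenoxy)-3,4,5-tribromophenoxy]-3,5-dibromophenyl hydrogen sulfate | O=S(=O)(O)Oc1cc(Br)cc(Br)c1Oc1cc(Br)c(Br)c(Br)c1Oc1ccc(Br)cc1N | intermediate
14 | 5-bromo-2-[2,3,4-tribromo-6-(2,4-dibromo-6-sulfonatooxyphenoxy)phenoxy]benzenediazonium, inner salt | [O-]S(=O)(=O)Oc1cc(Br)cc(Br)c1Oc1cc(Br)c(Br)c(Br)c1Oc1ccc(Br)cc1[N+]#N | intermediate (not isolated)
15 | bromoiesol B sulfate, 3,5-dibromo-2-[3,4,5-tribromo-2-(4-bromo-2-iodophenoxy)phenoxy]phenyl hydrogen sulfate | O=S(=O)(O)Oc1cc(Br)cc(Br)c1Oc1cc(Br)c(Br)c(Br)c1Oc1ccc(Br)cc1I | target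

**Step count and risks**

Total: 7 steps. Longest linear sequence: 6 steps (steps 2 to 7, from 5 to 15); step 1 is a one-step branch that joins at step 5.

Steps most likely to fail:

1. Step 1. The electron-poor dibromophenolate may attack the peroxide bond only slowly, so that persulfate is lost by homolysis and the product is eroded by further oxidation. Fallback: it sets out from 1 and comes back to the route at 4. ortho-Formylation of 1 with MgCl2, Et3N and paraformaldehyde in refluxing MeCN should give 3,5-dibromo-2-hydroxybenzaldehyde F1. Dakin oxidation with H2O2 in aq. NaOH at 0 °C → rt should then convert it into 3,5-dibromobenzene-1,2-diol F2. One equivalent of SO3·pyridine in MeCN at 0 °C without added base should finally sulfate the hydroxyl remote from bromine, which is the less hindered and more nucleophilic one, to give 4 after separation from any regioisomer.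

2. Step 5. Ligand coupling at iodine may be slowed by the low nucleophilicity and poor solubility of the doubly charged, doubly ortho-substituted phenoxide, so that attack at the nitro-activated ipso carbon of ring C, with cleavage of the ether between ring B and ring C, could compete. Fallback: it sets out from 9 and 4 and comes back to the route at 12, with step 4 bypassed. It is an Ullmann-type ether coupling with CuI, picolinic acid and K3PO4 in DMSO at 80 °C, in which copper should insert into the single C–I bond of 9 in preference to the C–Br bonds. This fallback makes no new compound and is entered as F0.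

3. Step 7. The aryl sulfate may be hydrolysed under the acidic diazotisation, or the diazonium group may be reduced to C–H instead of being replaced by iodide. Fallback: it sets out from 13 and comes back to the route at 15. Diazotisation and iodination are run in aqueous acid without regard for the sulfate, and the solvolysis is then completed with aq. HCl in dioxane at 50 °C to converge on 3,5-dibromo-2-[3,4,5-tribromo-2-(4-bromo-2-iodophenoxy)phenoxy]phenol F3. Its only hydroxyl is then sulfated with SO3·pyridine in pyridine at rt, and the product is brought to pH 7 with KHCO3 to give 15.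

**Further compounds**

F1 | step 1 | 3,5-dibromo-2-hydroxybenzaldehyde | O=Cc1cc(Br)cc(Br)c1O
F2 | step 1 | 3,5-dibromobenzene-1,2-diol | Oc1cc(Br)cc(Br)c1O
F0 | step 5 | none | none
F3 | step 7 | 3,5-dibromo-2-[3,4,5-tribromo-2-(4-bromo-2-iodophenoxy)phenoxy]phenol | Oc1cc(Br)cc(Br)c1Oc1cc(Br)c(Br)c(Br)c1Oc1ccc(Br)cc1I
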